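The route rests on cutting both aryl–carbon bonds of the CH2–C(=O) bridge that links C1' of ring B (the prenylated dimethoxyphenol ring) to C1 of ring A (the resorcinol ring). That bridge is read as a vinyl group whose future carbonyl carbon carries boron. In a single palladium-catalysed conjunctive coupling, ring A shifts from boron to the α-carbon while ring B is delivered to the terminal CH2, which fixes the position of the later ketone. The precursors are the boron ate complex made from 2,4-bis(methoxymethoxy)phenyllithium and vinylboronic acid pinacol ester, and a MOM-protected, pentasubstituted ring B aryl iodide. Oxidation and MOM removal finish the synthesis.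

Key step: step 7

Remark: licoriphenone has no stereocentre and no E/Z alkene. The only stereocentre that arises on the way (in 15 and 16) is carried as a racemate and is removed in step 9.

Step 1
Reactants: 1 3,5-dimethoxyphenol
Product: 2 (3,5-dimethoxyphenoxy)tri(propan-2-yl)silane
Conditions: TIPSCl, imidazole, DMF, rt
Reagents that add atoms: chlorotriisopropylsilane (TIPSCl), CC(C)[Si](Cl)(C(C)C)C(C)C
Why: Imidazole-promoted O-silylation of a phenol is routine, and the bulky, poorly coordinating triisopropylsilyl ether is chosen because it shields both ring carbons next to it and so prepares the regiochemistry of step 2.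

Step 2
Reactants: 2 (3,5-dimethoxyphenoxy)tri(propan-2-yl)silane; 3 prenyl bromide
Product: 5 [3,5-dimethoxy-4-(3-methylbut-2-en-1-yl)phenoxy]tri(propan-2-yl)silane, via C4 aryllithium 4 (not isolated)
Conditions: n-BuLi, THF, 0 °C to rt; then 3, −78 °C to rt
Reagents that add atoms: n-butyllithium, [Li]CCCC (supplies only the lithium of 4)
Why: Directed ortho-metalation should occur at C4, the only ring carbon flanked by two coordinating methoxy groups and remote from the silyl bulk, and the resulting aryllithium is alkylated by SN2 attack at the unhindered primary carbon of the allylic bromide.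

Step 3
Reactants: 5 [3,5-dimethoxy-4-(3-methylbut-2-en-1-yl)phenoxy]tri(propan-2-yl)silane
Product: 6 3,5-dimethoxy-4-(3-methylbut-2-en-1-yl)phenol
Conditions: n-Bu4NF, AcOH, THF, 0 °C to rt
Reagents that add atoms: none
Why: Fluoride-induced cleavage of the aryl silyl ether is driven by the strength of the silicon–fluorine bond, acetic acid keeps the medium near neutral, and the alkene and methyl ethers are inert.

Step 4
Reactants: 6 3,5-dimethoxy-4-(3-methylbut-2-en-1-yl)phenol
Product: 7 1,3-dimethoxy-5-(methoxymethoxy)-2-(3-methylbut-2-en-1-yl)benzene
Conditions: MOMCl, i-Pr2NEt, CH2Cl2, 0 °C to rt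
Reagents that add atoms: chloromethyl methyl ether (MOMCl), COCCl
Why: Base-mediated O-alkylation of the phenol (Williamson-type acetal formation) installs a small group that withstands organolithiums, palladium catalysis, perborate and the periodinane and that is also the strongest ortho-director on the ring.

Step 5
Reactants: 7 1,3-dimethoxy-5-(methoxymethoxy)-2-(3-methylbut-2-en-1-yl)benzene
Product: 9 2-iodo-3,5-dimethoxy-1-(methoxymethoxy)-4-(3-methylbut-2-en-1-yl)benzene, via ring B aryllithium 8 (not isolated)
Conditions: n-BuLi, THF, −20 to 0 °C; then I2, −78 °C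
Reagents that add atoms: iodine, [I][I]; n-butyllithium, [Li]CCCC (supplies only the lithium of 8)
Why: Directed ortho-metalation is steered by the cooperative OMOM and OMe groups to the carbon between them (the two such carbons are equivalent by symmetry), this complex-induced ring lithiation should be kinetically faster than deprotonation of the prenyl CH2, and the iodine quench at low temperature gives one mono-iodide without prolonged contact of the alkene with an electrophilic iodine source.

Step 6
Reactants: 10 4-bromoresorcinol
Product: 11 1-bromo-2,4-bis(methoxymethoxy)benzene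
Conditions: MOMCl, i-Pr2NEt, CH2Cl2, 0 °C to rt
Reagents that add atoms: chloromethyl methyl ether (MOMCl), COCCl
Why: Twofold base-mediated O-alkylation of the resorcinol hydroxyls gives acetals that survive n-BuLi, and the ortho acetal oxygen will stabilise the aryllithium of step 7 by coordination.

Step 7
Reactants: 11 1-bromo-2,4-bis(methoxymethoxy)benzene; 12 vinylboronic acid pinacol ester; 9 2-iodo-3,5-dimethoxy-1-(methoxymethoxy)-4-(3-methylbut-2-en-1-yl)benzene
Product: 15 racemic 2-{1-[2,4-bis(methoxymethoxy)phenyl]-2-[2,4-dimethoxy-6-(methoxymethoxy)-3-(3-methylbut-2-en-1-yl)phenyl]ethyl}-4,4,5,5-tetramethyl-1,3,2-dioxaborolane, via ring A aryllithium 13 (not isolated), via lithium boron ate complex 14 (not isolated)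
Conditions: 11 (1.3 equiv), n-BuLi, THF, −78 °C; 12, −78 °C to rt; evaporate, fresh THF; 9 (1.0 equiv), Pd(OAc)2 (5 mol %), 1,1'-bis(dicyclohexylphosphino)ferrocene (6 mol %), NaOTf (2 equiv), 60 °C
Reagents that add atoms: n-butyllithium, [Li]CCCC (supplies only the lithium of 13 and 14)
Why: Bromine–lithium exchange on 11 gives 13, whose addition to the vacant boron orbital of 12 gives the four-coordinate boronate 14, and stripping the volatiles removes 1-bromobutane so that no halide accompanies 14 into the catalysis. Oxidative addition of 9 to the zerovalent palladium generated in situ is followed by exchange of the bound iodide for weakly coordinating triflate (NaOTf); the cationic divalent arylpalladium then binds the vinyl π bond of 14, ring A moves from boron to the neighbouring carbon as palladium bonds to the terminal carbon, and reductive elimination forms the CH2–C1' bond and completes the turnover. The closest known reaction type is the palladium-catalysed conjunctive cross-coupling of aryl(vinyl)boronate complexes with aryl halides and triflates, here applied to an unusually crowded 2,6-dioxygenated iodide. No ring is closed, and the one new stereocentre (the boron-bearing carbon) is under no control because the ligand is achiral, so 15 should form as a racemate whose centre vanishes in step 9. Constitutional selectivity is built into the mechanism, because the group that leaves boron is necessarily attached to the carbon that keeps boron while the electrophile is attached to the CH2 terminus, which places the later carbonyl next to ring A. The chemoselectivity needed is metallate shift over direct boron-to-palladium aryl transfer and over β-hydride elimination, and it is served by the chelating, wide-bite-angle, electron-rich ferrocenyl bisphosphine, by halide removal, by the high migratory aptitude of the electron-rich ring A, by the small OMe and OMOM groups beside C1', and by the trisubstituted prenyl alkene being too hindered to compete for palladium.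

Step 8
Reactants: 15 racemic 1,2-diarylethyl pinacol boronate
Product: 16 racemic 1-[2,4-bis(methoxymethoxy)phenyl]-2-[2,4-dimethoxy-6-(methoxymethoxy)-3-(3-methylbut-2-en-1-yl)phenyl]ethan-1-ol
Conditions: NaBO3·4H2O, THF/H2O (1:1), rt
Reagents that add atoms: sodium perborate, [Na+].[Na+].O[B-]1(O)OO[B-](O)(O)OO1
Why: Boronate oxidation proceeds by addition of the perborate-derived hydroperoxide anion to boron and 1,2-shift of the benzylic carbon to oxygen, and the nearly neutral perborate medium spares the prenyl alkene and the acetals and limits protodeboronation of the sensitive benzylic carbon–boron bond, 16 remaining racemic.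

Step 9
Reactants: 16 racemic 1,2-diarylethanol
Product: 17 1-[2,4-bis(methoxymethoxy)phenyl]-2-[2,4-dimethoxy-6-(methoxymethoxy)-3-(3-methylbut-2-en-1-yl)phenyl]ethan-1-one
Conditions: Dess–Martin periodinane, NaHCO3, CH2Cl2, 0 °C to rt
Reagents that add atoms: none
Why: Dess–Martin oxidation (ligand exchange at hypervalent iodine followed by loss of the carbinol hydrogen) converts the secondary benzylic alcohol to the aryl ketone under buffered conditions that avoid ionisation of this electron-rich benzylic alcohol, leave the alkene and acetals untouched and erase the only stereocentre.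

Step 10
Reactants: 17 tris-MOM-protected deoxybenzoin
Product: 18 licoriphenone
Conditions: HCl (ca. 0.5 M), MeOH, rt
Reagents that add atoms: none
Why: Acid-catalysed transacetalisation to methanol releases all three phenols, the prenyl group cannot cyclise because both neighbouring oxygens are methyl ethers, and the ketone, deactivated by the hydrogen bond from the ring A ortho hydroxyl and by para donation, should resist attack of the ring B phenol at room temperature if the acid is neutralised as soon as conversion is complete.

Compound list
1 | 3,5-dimethoxyphenol | COc1cc(O)cc(OC)c1 | starting material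
2 | (3,5-dimethoxyphenoxy)tri(propan-2-yl)silane | COc1cc(O[Si](C(C)C)(C(C)C)C(C)C)cc(OC)c1 | intermediate
3 | prenyl bromide (1-bromo-3-methylbut-2-ene) | CC(C)=CCBr | starting material
4 | [2,6-dimethoxy-4-(triisopropylsilyloxy)phenyl]lithium | COc1cc(O[Si](C(C)C)(C(C)C)C(C)C)cc(OC)c1[Li] | intermediate
5 | [3,5-dimethoxy-4-(3-methylbut-2-en-1-yl)phenoxy]tri(propan-2-yl)silane | COc1cc(O[Si](C(C)C)(C(C)C)C(C)C)cc(OC)c1CC=C(C)C | intermediate
6 | 3,5-dimethoxy-4-(3-methylbut-2-en-1-yl)phenol | COc1cc(O)cc(OC)c1CC=C(C)C | intermediate
7 | 1,3-dimethoxy-5-(methoxymethoxy)-2-(3-methylbut-2-en-1-yl)benzene | COCOc1cc(OC)c(CC=C(C)C)c(OC)c1 | intermediate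
8 | [2,4-dimethoxy-6-(methoxymethoxy)-3-(3-methylbut-2-en-1-yl)phenyl]lithium | COCOc1cc(OC)c(CC=C(C)C)c(OC)c1[Li] | intermediate
9 | 2-iodo-3,5-dimethoxy-1-(methoxymethoxy)-4-(3-methylbut-2-en-1-yl)benzene | COCOc1cc(OC)c(CC=C(C)C)c(OC)c1I | intermediate
10 | 4-bromoresorcinol (4-bromobenzene-1,3-diol) | Oc1ccc(Br)c(O)c1 | starting material
11 | 1-bromo-2,4-bis(methoxymethoxy)benzene | COCOc1ccc(Br)c(OCOC)c1 | intermediate
12 | vinylboronic acid pinacol ester (2-ethenyl-4,4,5,5-tetramethyl-1,3,2-dioxaborolane) | C=CB1OC(C)(C)C(C)(C)O1 | starting material
13 | [2,4-bis(methoxymethoxy)phenyl]lithium | [Li]c1ccc(OCOC)cc1OCOC | intermediate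
14 | lithium [2,4-bis(methoxymethoxy)phenyl](ethenyl)(pinacolato)borate | [Li+].C=C[B-]1(c2ccc(OCOC)cc2OCOC)OC(C)(C)C(C)(C)O1 | intermediate
15 | racemic 2-{1-[2,4-bis(methoxymethoxy)phenyl]-2-[2,4-dimethoxy-6-(methoxymethoxy)-3-(3-methylbut-2-en-1-yl)phenyl]ethyl}-4,4,5,5-tetramethyl-1,3,2-dioxaborolane | COCOc1ccc(C(Cc2c(OCOC)cc(OC)c(CC=C(C)C)c2OC)B2OC(C)(C)C(C)(C)O2)c(OCOC)c1 | intermediate
16 | racemic 1-[2,4-bis(methoxymethoxy)phenyl]-2-[2,4-dimethoxy-6-(methoxymethoxy)-3-(3-methylbut-2-en-1-yl)phenyl]ethan-1-ol | COCOc1ccc(C(O)Cc2c(OCOC)cc(OC)c(CC=C(C)C)c2OC)c(OCOC)c1 | intermediate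
17 | 1-[2,4-bis(methoxymethoxy)phenyl]-2-[2,4-dimethoxy-6-(methoxymethoxy)-3-(3-methylbut-2-en-1-yl)phenyl]ethan-1-one | COCOc1ccc(C(=O)Cc2c(OCOC)cc(OC)c(CC=C(C)C)c2OC)c(OCOC)c1 | intermediate
18 | licoriphenone, 1-(2,4-dihydroxyphenyl)-2-[6-hydroxy-2,4-dimethoxy-3-(3-methylbut-2-en-1-yl)phenyl]ethan-1-one | COc1cc(O)c(CC(=O)c2ccc(O)cc2O)c(OC)c1CC=C(C)C | target

Total step count: 10. Longest linear sequence: 9 (steps 1–5 and 7–10, from 1).

Steps most likely to fail

Step 7. Oxidative addition, and above all alkene binding at the doubly ortho-substituted arylpalladium, may be so slow that other pathways take over. These are direct aryl transfer from boron to palladium, β-hydride elimination and protonolysis of the ate complex. The fallback builds the same two bonds stepwise by polar chemistry without palladium.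
- It sets out from 7, which is lithiated as in step 5 to 8.
- Trapping 8 with ethylene oxide (THF, −78 °C to rt) should give 2-[2,4-dimethoxy-6-(methoxymethoxy)-3-(3-methylbut-2-en-1-yl)phenyl]ethan-1-ol F1.
- Dess–Martin oxidation of F1 should give [2,4-dimethoxy-6-(methoxymethoxy)-3-(3-methylbut-2-en-1-yl)phenyl]acetaldehyde F2.
- Addition of 13 (from 11 and n-BuLi, THF, −78 °C) to F2 should give the alcohol 16, where the route is rejoined.

Step 10. Once the ring B phenol is free, protic acid may drive its cyclodehydration onto the ketone. Acid may also add solvent across the prenyl alkene before the last acetal has fallen. The fallback exchanges the protecting groups, so that no protic acid meets the free phenol–ketone pair.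
- It sets out from 17, which is treated with TESOTf and 2,2'-bipyridyl in CH3CN (0 °C to rt).
- These conditions are known to convert aryl MOM ethers directly into aryl triethylsilyl ethers. They should give 1-[2,4-bis(triethylsilyloxy)phenyl]-2-[2,4-dimethoxy-3-(3-methylbut-2-en-1-yl)-6-(triethylsilyloxy)phenyl]ethan-1-one F3.
- Buffered fluoride (n-Bu4NF, AcOH, THF, 0 °C) then releases the three phenols and the route comes back at 18.

Step 5. Deprotonation at the benzylic–allylic CH2 of the prenyl chain may compete with ring lithiation, or lithiation may stay incomplete. The fallback replaces metalation by electrophilic aromatic substitution on the much more nucleophilic free phenol.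
- It sets out from 6, which is iodinated with one equivalent of I2 and NaHCO3 in THF/H2O at 0 °C.
- The para position is blocked and the two ortho positions are equivalent, so this should give 2-iodo-3,5-dimethoxy-4-(3-methylbut-2-en-1-yl)phenol F4.
- O-alkylation of F4 with MOMCl and i-Pr2NEt in CH2Cl2 brings the route back at 9.

Further compounds
F1 | step 7 | 2-[2,4-dimethoxy-6-(methoxymethoxy)-3-(3-methylbut-2-en-1-yl)phenyl]ethan-1-ol | COCOc1cc(OC)c(CC=C(C)C)c(OC)c1CCO
F2 | step 7 | [2,4-dimethoxy-6-(methoxymethoxy)-3-(3-methylbut-2-en-1-yl)phenyl]acetaldehyde | COCOc1cc(OC)c(CC=C(C)C)c(OC)c1CC=O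
F3 | step 10 | 1-[2,4-bis(triethylsilyloxy)phenyl]-2-[2,4-dimethoxy-3-(3-methylbut-2-en-1-yl)-6-(triethylsilyloxy)phenyl]ethan-1-one | CC[Si](CC)(CC)Oc1ccc(C(=O)Cc2c(O[Si](CC)(CC)CC)cc(OC)c(CC=C(C)C)c2OC)c(O[Si](CC)(CC)CC)c1
F4 | step 5 | 2-iodo-3,5-dimethoxy-4-(3-methylbut-2-en-1-yl)phenol | Ic1c(O)cc(OC)c(CC=C(C)C)c1OC
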